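**Strategy.** The cyclopentanone ring is cut across its aldol array C9(=O)–C10–C11(OH), in prostanoic acid numbering, so that bonds C10–C11 and C8–C9 are made together. The three ring carbons C11–C12–C8 are stored as a strained donor–acceptor cyclopropane (silyloxy donor on C11, benzyl ester acceptor on C8, complete C13–C20 chain on C12). Lewis-acid cleavage of its C8–C11 bond and capture by ketene diethyl acetal, a CH2–C(=O) synthon for C10–C9, should give the cyclopentanone in one formal [3+2] cycloaddition and set the C11 carbinol centre trans to the C12 chain. The C8 ester is a temporary activating group: its decarboxylation later delivers the allyl handle for the acid chain.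

Key step: step 9

Remark: atoms are numbered as in prostanoic acid (C1–C7 acid chain, C8–C12 ring, C13–C20 hydroxylated chain); compounds 13, 15, 16 and 18 are drawn as the trans C8 epimer although C8 is stereochemically labile there and both epimers converge; the ligand antipode in step 8 is assumed by analogy with monosubstituted donor alkenes and would be exchanged for its enantiomer if the sense of induction proved opposite.

Step 1
Reactants: 1 (R)-but-3-yn-2-ol
Product: 2 (R)-tert-butyl(but-3-yn-2-yloxy)dimethylsilane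
Conditions: TBSCl, imidazole, DMF, 0 °C to rt
Reagents that add atoms: tert-butyldimethylsilyl chloride (TBSCl), CC(C)(C)[Si](C)(C)Cl
Why: Imidazole-promoted O-silylation (silyl ether formation) masks the C19 hydroxyl, whose R configuration comes from the commercial alcohol and is not touched.

Step 2
Reactants: 2 (R)-tert-butyl(but-3-yn-2-yloxy)dimethylsilane, 3 (R)-2-(but-3-en-1-yl)oxirane
Product: 5 (5R,9R)-9-[(tert-butyldimethylsilyl)oxy]dec-1-en-7-yn-5-ol, via lithium acetylide 4 (not isolated)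
Conditions: n-BuLi, THF, −78 °C; BF3·OEt2; then 3, −78 °C; aq. NH4Cl
Reagents that add atoms: none
Why: BF3-promoted opening of a terminal epoxide by a lithium acetylide (Yamaguchi–Hirao alkynylation) takes place at the unsubstituted carbon, so the C16–C17 bond forms and the C15 carbinol centre is carried over unchanged from epoxide 3.

Step 3
Reactants: 5 (5R,9R)-9-[(tert-butyldimethylsilyl)oxy]dec-1-en-7-yn-5-ol
Product: 6 (5R,9R)-5,9-bis[(tert-butyldimethylsilyl)oxy]dec-1-en-7-yne
Conditions: TBSCl, imidazole, DMF, rt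
Reagents that add atoms: tert-butyldimethylsilyl chloride (TBSCl), CC(C)(C)[Si](C)(C)Cl
Why: Silyl ether formation protects the C15 hydroxyl with the same group as C19, so that one fluoride treatment removes all silyl groups at the end.

Step 4
Reactants: 6 (5R,9R)-5,9-bis[(tert-butyldimethylsilyl)oxy]dec-1-en-7-yne
Product: 8 (5R,9R)-5,9-bis[(tert-butyldimethylsilyl)oxy]dec-7-yn-1-ol, via B-alkyl-9-borabicyclo[3.3.1]nonane 7 (not isolated)
Conditions: 9-BBN, THF, 0 °C to rt; then NaOH, H2O2, 0 °C
Reagents that add atoms: hydrogen peroxide, OO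
Why: Anti-Markovnikov hydroboration–oxidation places oxygen on C11, because 9-BBN adds to the terminal alkene far faster than to the hindered internal alkyne.

Step 5
Reactants: 8 (5R,9R)-5,9-bis[(tert-butyldimethylsilyl)oxy]dec-7-yn-1-ol
Product: 9 (5R,9R)-5,9-bis[(tert-butyldimethylsilyl)oxy]decan-1-ol
Conditions: H2 (1 atm), 10% Pd/C, EtOAc, rt
Reagents that add atoms: none
Why: Catalytic hydrogenation saturates the C17–C18 alkyne at a stage where no other reducible group is present, and leaves the silyl ethers and both stereocentres untouched.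

Step 6
Reactants: 9 (5R,9R)-5,9-bis[(tert-butyldimethylsilyl)oxy]decan-1-ol
Product: 10 (5S,9R)-5,9-bis[(tert-butyldimethylsilyl)oxy]decanal
Conditions: Dess–Martin periodinane, NaHCO3, CH2Cl2, 0 °C to rt
Reagents that add atoms: none
Why: Dess–Martin oxidation converts the primary alcohol into the C11 aldehyde under buffered, non-epimerising conditions (the descriptor at C15 changes only through the priority rules).

Step 7
Reactants: 10 (5S,9R)-5,9-bis[(tert-butyldimethylsilyl)oxy]decanal
Product: 11 (1Z,5S,9R)-1,5,9-tris[(tert-butyldimethylsilyl)oxy]dec-1-ene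
Conditions: TBSOTf, Et3N, CH2Cl2, 0 °C to rt; chromatography on Et3N-deactivated silica
Reagents that add atoms: tert-butyldimethylsilyl trifluoromethanesulfonate (TBSOTf), CC(C)(C)[Si](C)(C)OS(=O)(=O)C(F)(F)F
Why: Soft enolisation of the aldehyde (silyl triflate and amine) should give mainly the Z silyl enol ether, and the Z geometry matters because it becomes the cis relationship of O11 and the C12 chain in the cyclopropane.

Step 8
Reactants: 11 (1Z,5S,9R)-1,5,9-tris[(tert-butyldimethylsilyl)oxy]dec-1-ene, 12 benzyl diazoacetate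
Product: 13 benzyl (1R,2R,3R)-2-[(tert-butyldimethylsilyl)oxy]-3-[(3S,7R)-3,7-bis[(tert-butyldimethylsilyl)oxy]octyl]cyclopropane-1-carboxylate
Conditions: (CuOTf)2·C6H6 (1 mol%), (S,S)-2,2′-isopropylidenebis(4-tert-butyl-2-oxazoline) (2.2 mol%), CH2Cl2, 0 °C to rt, slow addition of 12
Reagents that add atoms: none
Why: Monovalent copper–bis(oxazoline)-catalysed asymmetric cyclopropanation adds the carbene syn and stereospecifically, so the Z alkene gives the cis O11/C12-alkyl cyclopropane, the C2-symmetric ligand selects the alkene face and thereby fixes C11 and C12 together, and the ester should sit mainly trans to both (its configuration is lost in step 9).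

Step 9
Reactants: 13 benzyl (1R,2R,3R)-2-[(tert-butyldimethylsilyl)oxy]-3-[(3S,7R)-3,7-bis[(tert-butyldimethylsilyl)oxy]octyl]cyclopropane-1-carboxylate, 14 1,1-diethoxyethene (ketene diethyl acetal)
Product: 16 benzyl (1R,2R,3R)-3-[(tert-butyldimethylsilyl)oxy]-2-[(3S,7R)-3,7-bis[(tert-butyldimethylsilyl)oxy]octyl]-5-oxocyclopentane-1-carboxylate, via diethyl ketal cycloadduct 15 (not isolated)
Conditions: SnCl4 (1.1 equiv), CH2Cl2, −78 °C; then 14 (3 equiv, slow addition), −78 to −40 °C; aq. NaHCO3; crude 15 in THF, 0.5 M aq. HCl, 0 °C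
Reagents that add atoms: water, O
Why: SnCl4 binds the ester carbonyl of 13 and the push–pull C8–C11 bond (silyloxy donor on C11, ester acceptor on C8) heterolyses with release of ring strain to a silyloxocarbenium (C11)/tin ester enolate (C8) ion pair; the nucleophilic CH2 of 14 adds to C11 (new C10–C11 bond), the resulting diethoxycarbenium ion at C9 is captured by the enolate carbon C8 (new C8–C9 bond), and the ketal 15 is then hydrolysed to the ketone. The closest known reaction type is the Lewis-acid-mediated formal [3+2] cycloaddition of 2-alkoxy- and 2-silyloxycyclopropane carboxylates with silyl enol ethers, run here with a ketene acetal so that C9 arrives at the ketone oxidation level. The cyclopentane closes by a 5-(enolexo)-exo-trig attack of the enolate on the carboxonium carbon. C11 is set by attack of 14 anti to the departing C8–C11 bond (inversion at C11), which turns the cis O11/alkyl cyclopropane into the 11,12-trans cyclopentane; C12 is carried over unchanged from 13; C8 forms as an epimerisable β-keto ester centre that is set again in step 10. The step needs cleavage of C8–C11 only (the single vicinal donor–acceptor bond), retention of the bulky silyl group on O11 at −78 °C (which also blocks capture of the C9 cation by oxygen as an oxetane), and ring closure at carbon, which the five-membered transition state favours over the seven-membered O-attack.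

Step 10
Reactants: 16 benzyl (1R,2R,3R)-3-[(tert-butyldimethylsilyl)oxy]-2-[(3S,7R)-3,7-bis[(tert-butyldimethylsilyl)oxy]octyl]-5-oxocyclopentane-1-carboxylate, 17 allyl methyl carbonate
Product: 19 (2R,3R,4R)-2-allyl-4-[(tert-butyldimethylsilyl)oxy]-3-[(3S,7R)-3,7-bis[(tert-butyldimethylsilyl)oxy]octyl]cyclopentan-1-one, via β-keto acid 18 (not isolated)
Conditions: H2 (1 atm), 10% Pd/C, THF, 0 °C; filtration under Ar; then 17, Pd(PPh3)4 (5 mol%), THF, 0 °C to rt
Reagents that add atoms: none
Why: Hydrogenolysis frees the β-keto acid under neutral conditions, zerovalent palladium ionises 17 to a π-allyl complex whose β-keto carboxylate loses CO2 to an enolate located only at C8, and allylation of this enolate (Tsuji–Trost-type decarboxylative allylation) should occur anti to the neighbouring C12 chain to give the 8,12-trans ketone, which is also the thermodynamic epimer.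

Step 11
Reactants: 19 (2R,3R,4R)-2-allyl-4-[(tert-butyldimethylsilyl)oxy]-3-[(3S,7R)-3,7-bis[(tert-butyldimethylsilyl)oxy]octyl]cyclopentan-1-one, 20 methyl hex-5-enoate
Product: 21 methyl (5Z)-7-[(1R,2R,3R)-3-[(tert-butyldimethylsilyl)oxy]-2-[(3S,7R)-3,7-bis[(tert-butyldimethylsilyl)oxy]octyl]-5-oxocyclopentyl]hept-5-enoate
Conditions: [Ru(NO3)(=CH-C6H4-2-OiPr)(κ2C,C-NHC)] (NHC = cyclometalated 1-adamantyl-3-(2,6-diisopropylphenyl)imidazolin-2-ylidene; Z-selective Grubbs-type catalyst, 5 mol%), 20 (4 equiv), THF, 35 °C, Ar sweep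
Reagents that add atoms: none
Why: Z-selective olefin cross-metathesis builds the C5=C6 bond, because the cyclometalated ruthenium alkylidene forms side-bound metallacycles that place both substituents syn, and the excess of 20 suppresses homodimerisation of 19.

Step 12
Reactants: 21 methyl (5Z)-7-[(1R,2R,3R)-3-[(tert-butyldimethylsilyl)oxy]-2-[(3S,7R)-3,7-bis[(tert-butyldimethylsilyl)oxy]octyl]-5-oxocyclopentyl]hept-5-enoate
Product: 22 methyl (5Z)-7-[(1R,2R,3R)-3-hydroxy-2-[(3S,7R)-3,7-dihydroxyoctyl]-5-oxocyclopentyl]hept-5-enoate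
Conditions: HF·pyridine, pyridine, THF, 0 °C to rt
Reagents that add atoms: none
Why: Buffered HF·pyridine cleaves the three secondary silyl ethers (fluoride-driven desilylation) at an acidity at which the β-hydroxy cyclopentanone should neither dehydrate nor epimerise at C8.

Step 13
Reactants: 22 methyl (5Z)-7-[(1R,2R,3R)-3-hydroxy-2-[(3S,7R)-3,7-dihydroxyoctyl]-5-oxocyclopentyl]hept-5-enoate
Product: 23 (5Z)-7-[(1R,2R,3R)-3-hydroxy-2-[(3S,7R)-3,7-dihydroxyoctyl]-5-oxocyclopentyl]hept-5-enoic acid (target)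
Conditions: porcine liver esterase, phosphate buffer pH 7.5, acetone (10% v/v), 30 °C
Reagents that add atoms: water, O
Why: Enzymatic ester hydrolysis at neutral pH frees the C1 acid without the base- or acid-induced dehydration to the cyclopentenone that chemical hydrolysis of a β-hydroxy cyclopentanone would risk.

**Compound list**

1 | (R)-but-3-yn-2-ol | C[C@@H](O)C#C | starting material
2 | (R)-tert-butyl(but-3-yn-2-yloxy)dimethylsilane | C[C@@H](O[Si](C)(C)C(C)(C)C)C#C | intermediate
3 | (R)-2-(but-3-en-1-yl)oxirane | C=CCC[C@@H]1CO1 | starting material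
4 | lithium (R)-3-[(tert-butyldimethylsilyl)oxy]but-1-yn-1-ide | C[C@@H](O[Si](C)(C)C(C)(C)C)C#C[Li] | intermediate
5 | (5R,9R)-9-[(tert-butyldimethylsilyl)oxy]dec-1-en-7-yn-5-ol | C[C@@H](O[Si](C)(C)C(C)(C)C)C#CC[C@H](O)CCC=C | intermediate
6 | (5R,9R)-5,9-bis[(tert-butyldimethylsilyl)oxy]dec-1-en-7-yne | C[C@@H](O[Si](C)(C)C(C)(C)C)C#CC[C@H](O[Si](C)(C)C(C)(C)C)CCC=C | intermediate
7 | 9-[(5R,9R)-5,9-bis[(tert-butyldimethylsilyl)oxy]dec-7-yn-1-yl]-9-borabicyclo[3.3.1]nonane | C[C@@H](O[Si](C)(C)C(C)(C)C)C#CC[C@H](O[Si](C)(C)C(C)(C)C)CCCCB1C2CCCC1CCC2 | intermediate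
8 | (5R,9R)-5,9-bis[(tert-butyldimethylsilyl)oxy]dec-7-yn-1-ol | C[C@@H](O[Si](C)(C)C(C)(C)C)C#CC[C@H](O[Si](C)(C)C(C)(C)C)CCCCO | intermediate
9 | (5R,9R)-5,9-bis[(tert-butyldimethylsilyl)oxy]decan-1-ol | C[C@@H](O[Si](C)(C)C(C)(C)C)CCC[C@H](O[Si](C)(C)C(C)(C)C)CCCCO | intermediate
10 | (5S,9R)-5,9-bis[(tert-butyldimethylsilyl)oxy]decanal | C[C@@H](O[Si](C)(C)C(C)(C)C)CCC[C@H](O[Si](C)(C)C(C)(C)C)CCCC=O | intermediate
11 | (1Z,5S,9R)-1,5,9-tris[(tert-butyldimethylsilyl)oxy]dec-1-ene | C[C@@H](O[Si](C)(C)C(C)(C)C)CCC[C@H](O[Si](C)(C)C(C)(C)C)CC/C=C\O[Si](C)(C)C(C)(C)C | intermediate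
12 | benzyl diazoacetate | [N-]=[N+]=CC(=O)OCc1ccccc1 | starting material
13 | benzyl (1R,2R,3R)-2-[(tert-butyldimethylsilyl)oxy]-3-[(3S,7R)-3,7-bis[(tert-butyldimethylsilyl)oxy]octyl]cyclopropane-1-carboxylate | C[C@@H](O[Si](C)(C)C(C)(C)C)CCC[C@H](O[Si](C)(C)C(C)(C)C)CC[C@H]1[C@@H](O[Si](C)(C)C(C)(C)C)[C@@H]1C(=O)OCc1ccccc1 | intermediate
14 | 1,1-diethoxyethene (ketene diethyl acetal) | C=C(OCC)OCC | starting material
15 | benzyl (1R,2R,3R)-5,5-diethoxy-3-[(tert-butyldimethylsilyl)oxy]-2-[(3S,7R)-3,7-bis[(tert-butyldimethylsilyl)oxy]octyl]cyclopentane-1-carboxylate | C[C@@H](O[Si](C)(C)C(C)(C)C)CCC[C@H](O[Si](C)(C)C(C)(C)C)CC[C@H]1[C@H](O[Si](C)(C)C(C)(C)C)CC(OCC)(OCC)[C@@H]1C(=O)OCc1ccccc1 | intermediate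
16 | benzyl (1R,2R,3R)-3-[(tert-butyldimethylsilyl)oxy]-2-[(3S,7R)-3,7-bis[(tert-butyldimethylsilyl)oxy]octyl]-5-oxocyclopentane-1-carboxylate | C[C@@H](O[Si](C)(C)C(C)(C)C)CCC[C@H](O[Si](C)(C)C(C)(C)C)CC[C@H]1[C@H](O[Si](C)(C)C(C)(C)C)CC(=O)[C@@H]1C(=O)OCc1ccccc1 | intermediate
17 | allyl methyl carbonate | COC(=O)OCC=C | starting material
18 | (1R,2R,3R)-3-[(tert-butyldimethylsilyl)oxy]-2-[(3S,7R)-3,7-bis[(tert-butyldimethylsilyl)oxy]octyl]-5-oxocyclopentane-1-carboxylic acid | C[C@@H](O[Si](C)(C)C(C)(C)C)CCC[C@H](O[Si](C)(C)C(C)(C)C)CC[C@H]1[C@H](O[Si](C)(C)C(C)(C)C)CC(=O)[C@@H]1C(=O)O | intermediate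
19 | (2R,3R,4R)-2-allyl-4-[(tert-butyldimethylsilyl)oxy]-3-[(3S,7R)-3,7-bis[(tert-butyldimethylsilyl)oxy]octyl]cyclopentan-1-one | C[C@@H](O[Si](C)(C)C(C)(C)C)CCC[C@H](O[Si](C)(C)C(C)(C)C)CC[C@H]1[C@H](O[Si](C)(C)C(C)(C)C)CC(=O)[C@@H]1CC=C | intermediate
20 | methyl hex-5-enoate | C=CCCCC(=O)OC | starting material
21 | methyl (5Z)-7-[(1R,2R,3R)-3-[(tert-butyldimethylsilyl)oxy]-2-[(3S,7R)-3,7-bis[(tert-butyldimethylsilyl)oxy]octyl]-5-oxocyclopentyl]hept-5-enoate | C[C@@H](O[Si](C)(C)C(C)(C)C)CCC[C@H](O[Si](C)(C)C(C)(C)C)CC[C@H]1[C@H](O[Si](C)(C)C(C)(C)C)CC(=O)[C@@H]1C/C=C\CCCC(=O)OC | intermediate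
22 | methyl (5Z)-7-[(1R,2R,3R)-3-hydroxy-2-[(3S,7R)-3,7-dihydroxyoctyl]-5-oxocyclopentyl]hept-5-enoate | C[C@@H](O)CCC[C@H](O)CC[C@H]1[C@H](O)CC(=O)[C@@H]1C/C=C\CCCC(=O)OC | intermediate
23 | (5Z)-7-[(1R,2R,3R)-3-hydroxy-2-[(3S,7R)-3,7-dihydroxyoctyl]-5-oxocyclopentyl]hept-5-enoic acid (CNP0414125.1) | C[C@@H](O)CCC[C@H](O)CC[C@H]1[C@H](O)CC(=O)[C@@H]1C/C=C\CCCC(=O)O | target

**Step count and risks**

Total step count: 13. Longest linear sequence: 13 steps (1 to 23); compounds 3, 12, 14, 17 and 20 are bought.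

The three steps most likely to fail:

Step 9 (key step). The Lewis acid may oligomerise the ketene acetal faster than it opens the cyclopropane. The silyl group may be lost from O11, after which the alkoxide captures the C9 cation at oxygen. The ion pair may also open fully, so that C10 attacks C11 from both faces and the C11 configuration erodes. The fallback makes the same two bonds in two separate operations. It sets out from 13, whose ester enolate (LiN(iPr)2, THF, −78 °C) is C-acylated with N-methoxy-N-methylacetamide to give the 1-acetyl cyclopropane F1 (C8–C9 bond). TBSOTf and Et3N convert the methyl ketone, whose only enolisable position is C10, into the 1-(silyloxy)vinyl cyclopropane F2. Et2AlCl (CH2Cl2, −78 °C) then triggers the Lewis-acid vinylcyclopropane-to-cyclopentene rearrangement of this donor-substituted vinylcyclopropane (C10–C11 bond), giving the cyclic silyl enol ether F3, with the C11 silyloxy group expected trans to the C12 chain on steric grounds. Mild aqueous acid hydrolyses F3 to 16, where the route is rejoined.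

Step 8. Carbene transfer to a Z-1,2-disubstituted silyl enol ether may show poor facial selectivity under ligand control, and carbene dimerisation may compete. The fallback replaces catalyst control by separation of diastereomers. It sets out from 11, which is cyclopropanated with an achiral catalyst (dirhodium tetraacetate, Rh2(OAc)4, slow addition of 12) to give 13 together with the ring-diastereomeric cyclopropane F4. The mixture is taken through step 9 unchanged, F4 giving the diastereomeric ketal F5 and then the diastereomeric keto ester F6. Because C15 and C19 are fixed, 16 and F6 are diastereomers and are separated by preparative HPLC; the route is rejoined at 16.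

Step 11. The cross-metathesis may stall, the Z-selectivity may erode, or the allyl double bond may migrate. The fallback builds the C5=C6 bond by olefination instead. It sets out from 19, whose allyl group is ozonised (O3, CH2Cl2, −78 °C; PPh3) to the keto aldehyde F7. A salt-free Z-selective Wittig reaction with the ylide from (5-methoxy-5-oxopentyl)triphenylphosphonium bromide (NaN(SiMe3)2, 1.0 equiv, THF, −78 °C) then gives 21, where the route is rejoined; the aldehyde should react far faster than the hindered ring ketone, and the single equivalent of base limits enolisation towards C10.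

Further compounds
F1 | step 9 | benzyl (1S,2R,3R)-1-acetyl-2-[(tert-butyldimethylsilyl)oxy]-3-[(3S,7R)-3,7-bis[(tert-butyldimethylsilyl)oxy]octyl]cyclopropane-1-carboxylate | C[C@@H](O[Si](C)(C)C(C)(C)C)CCC[C@H](O[Si](C)(C)C(C)(C)C)CC[C@H]1[C@@H](O[Si](C)(C)C(C)(C)C)[C@@]1(C(C)=O)C(=O)OCc1ccccc1
F2 | step 9 | benzyl (1S,2R,3R)-2-[(tert-butyldimethylsilyl)oxy]-1-[1-[(tert-butyldimethylsilyl)oxy]ethenyl]-3-[(3S,7R)-3,7-bis[(tert-butyldimethylsilyl)oxy]octyl]cyclopropane-1-carboxylate | C[C@@H](O[Si](C)(C)C(C)(C)C)CCC[C@H](O[Si](C)(C)C(C)(C)C)CC[C@H]1[C@@H](O[Si](C)(C)C(C)(C)C)[C@@]1(C(=C)O[Si](C)(C)C(C)(C)C)C(=O)OCc1ccccc1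
F3 | step 9 | benzyl (4R,5R)-2,4-bis[(tert-butyldimethylsilyl)oxy]-5-[(3S,7R)-3,7-bis[(tert-butyldimethylsilyl)oxy]octyl]cyclopent-1-ene-1-carboxylate | C[C@@H](O[Si](C)(C)C(C)(C)C)CCC[C@H](O[Si](C)(C)C(C)(C)C)CC[C@H]1[C@H](O[Si](C)(C)C(C)(C)C)CC(O[Si](C)(C)C(C)(C)C)=C1C(=O)OCc1ccccc1
F4 | step 8 | benzyl (1S,2S,3S)-2-[(tert-butyldimethylsilyl)oxy]-3-[(3S,7R)-3,7-bis[(tert-butyldimethylsilyl)oxy]octyl]cyclopropane-1-carboxylate | C[C@@H](O[Si](C)(C)C(C)(C)C)CCC[C@H](O[Si](C)(C)C(C)(C)C)CC[C@@H]1[C@H](O[Si](C)(C)C(C)(C)C)[C@H]1C(=O)OCc1ccccc1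
F5 | step 8 | benzyl (1S,2S,3S)-5,5-diethoxy-3-[(tert-butyldimethylsilyl)oxy]-2-[(3S,7R)-3,7-bis[(tert-butyldimethylsilyl)oxy]octyl]cyclopentane-1-carboxylate | C[C@@H](O[Si](C)(C)C(C)(C)C)CCC[C@H](O[Si](C)(C)C(C)(C)C)CC[C@@H]1[C@@H](O[Si](C)(C)C(C)(C)C)CC(OCC)(OCC)[C@H]1C(=O)OCc1ccccc1
F6 | step 8 | benzyl (1S,2S,3S)-3-[(tert-butyldimethylsilyl)oxy]-2-[(3S,7R)-3,7-bis[(tert-butyldimethylsilyl)oxy]octyl]-5-oxocyclopentane-1-carboxylate | C[C@@H](O[Si](C)(C)C(C)(C)C)CCC[C@H](O[Si](C)(C)C(C)(C)C)CC[C@@H]1[C@@H](O[Si](C)(C)C(C)(C)C)CC(=O)[C@H]1C(=O)OCc1ccccc1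
F7 | step 11 | 2-[(1R,2R,3R)-3-[(tert-butyldimethylsilyl)oxy]-2-[(3S,7R)-3,7-bis[(tert-butyldimethylsilyl)oxy]octyl]-5-oxocyclopentyl]acetaldehyde | C[C@@H](O[Si](C)(C)C(C)(C)C)CCC[C@H](O[Si](C)(C)C(C)(C)C)CC[C@H]1[C@H](O[Si](C)(C)C(C)(C)C)CC(=O)[C@@H]1CC=O
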